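The plan cuts the seven-membered ring between its CH2 carbon (C7) and ring A carbon C9, which lies meta to both ring A oxygens and is out of reach of cationic cyclisation. The neighbouring C8, a CH bearing ring B and a 4-hydroxyphenyl group, is what a 1,1-diarylethene gives when hydride goes to its internal carbon and a metal to its terminus. In one flask, copper hydride hydroboration therefore sets C8 and an intramolecular B-alkyl Suzuki–Miyaura coupling forms C7–C9, closing the ring. The precursor is an enantiopure trans-2,3-diaryl-2,3-dihydrobenzofuran with a triflate at C9, a MOM ether at C13 and a 1-(4-methoxyphenyl)vinyl group on ring B. A second dihydrofuran and global demethylation finish the synthesis.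

Key step: step 12

Atom labels: C2 and C3 are the sp3 carbons of the first dihydrofuran (C2 carries the 4-oxygenated phenyl group, C3 carries ring B). C7 is the CH2 and C8 the CH(aryl) carbon of the seven-membered ring. Ring A, the central benzene, is numbered C9 (bonded to C7), C10 (bonded to C3), C11 (bonded to the first dihydrofuran oxygen), C12 (CH), C13 (bonded to the second phenolic oxygen) and C14 (bonded to C3'). Ring B is the fused dioxygenated benzene that joins C3 and C8. C2' and C3' are the sp3 carbons of the second dihydrofuran.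

Assumption 1: the sense of induction of the copper catalyst at C8 cannot be derived with confidence for this substrate, so the (R)-ligand is written and its antipode is to be taken should a trial run give the 8R epimer.

Assumption 2: (2R,5R)-2,5-dimethylthiolane is taken as a purchased reagent and is chosen by analogy with the sense of its benzylidene transfer to aldehydes; its antipode is to be taken should a trial run give the (2'S,3'S) isomer.

**Route**

Step 1
Reactants: 1 3,5-dimethoxybenzoic acid
Product: 2 2-bromo-3,5-dimethoxybenzoic acid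
Conditions: NBS, MeCN, 0 °C to rt
Reagents that add atoms: N-bromosuccinimide, O=C1CCC(=O)N1Br
Why: Electrophilic aromatic bromination should take the 2-position, para to one methoxy group and ortho to the other, in preference to the more hindered position between the two ethers, and this places the later cross-coupling handle on ring B.

Step 2
Reactants: 2 2-bromo-3,5-dimethoxybenzoic acid; 3 phloroglucinol
Product: 5 (2-bromo-3,5-dimethoxyphenyl)(2,4,6-trihydroxyphenyl)methanone, via acid chloride 4 (not isolated)
Conditions: (COCl)2, cat. DMF, CH2Cl2, rt; then 3, AlCl3, PhNO2–CH2Cl2, 0 °C to rt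
Reagents that add atoms: none
Why: Friedel–Crafts acylation of the symmetric, highly nucleophilic triol can give only one C-acyl product, and the ring B methoxy groups sit meta to the carbonyl, where AlCl3 has no chelation-assisted path to cleave them.

Step 3
Reactants: 5 trihydroxy ketone
Product: 6 (2-bromo-3,5-dimethoxyphenyl)[2,6-dihydroxy-4-(methoxymethoxy)phenyl]methanone
Conditions: MOMCl (1.0 equiv), iPr2NEt, CH2Cl2, 0 °C
Reagents that add atoms: chloromethyl methyl ether, COCCl
Why: Williamson-type O-alkylation should select the para hydroxyl because the two ortho hydroxyls are hydrogen-bonded to and shielded by the aroyl group, which marks the oxygen destined for C13 and leaves the two equivalent ortho oxygens for the dihydrofuran and the triflate.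

Step 4
Reactants: 6 mono-MOM ketone
Product: 8 racemic 2-[(2-bromo-3,5-dimethoxyphenyl)(4-methylbenzenesulfonyl)methyl]-5-(methoxymethoxy)benzene-1,3-diol, via benzhydrol 7 (not isolated)
Conditions: NaBH4, THF–MeOH, 0 °C; then TolSO2Na, AcOH–H2O, rt
Reagents that add atoms: sodium p-toluenesulfinate, Cc1ccc(cc1)S(=O)[O-].[Na+]
Why: Borohydride reduction of the diaryl ketone in the cold gives a benzhydrol electron-rich enough to ionise in weak acid that leaves the MOM acetal intact, and SN1-type S-alkylation of the sulfinate stores the latent ortho-quinone methide as a sulfone whose single, racemic centre is erased in step 6.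

Step 5
Reactants: 9 4-methoxybenzyl alcohol
Product: 10 1-(4-methoxybenzyl)tetrahydrothiophen-1-ium tetrafluoroborate
Conditions: tetrahydrothiophene, HBF4·OEt2, CH2Cl2, 0 °C to rt
Reagents that add atoms: tetrahydrothiophene, C1CCSC1; tetrafluoroboric acid (diethyl ether complex), [H+].F[B-](F)(F)F
Why: Acid-promoted SN1 alkylation of the sulfide by the 4-methoxybenzyl cation gives the sulfonium salt, and the non-nucleophilic counter-ion cannot reverse the alkylation.

Step 6
Reactants: 8 racemic sulfone; 10 sulfonium salt
Product: 13 racemic trans-3-(2-bromo-3,5-dimethoxyphenyl)-2-(4-methoxyphenyl)-6-(methoxymethoxy)-2,3-dihydro-1-benzofuran-4-ol, via quinone methide 11 (not isolated), via sulfonium ylide 12 (not isolated)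
Conditions: Cs2CO3, 10 (excess), MeCN, 0 °C to rt
Reagents that add atoms: none
Why: Base expels sulfinate to unveil the ortho-quinone methide and deprotonates the sulfonium salt, and the formal [4+1] annulation (conjugate addition of the ylide, then 5-exo-tet displacement of tetrahydrothiophene by the phenoxide) should close the dihydrofuran with the two aryl groups trans, as favoured by the anti addition–SN2 sequence and by thermodynamics, while the second ortho oxygen, which can slow the addition by ionising but has no productive path of its own, stays as the free phenol on C9.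

Step 7
Reactants: 13 racemic trans phenol
Product: 14 (2S,3R)-3-(2-bromo-3,5-dimethoxyphenyl)-2-(4-methoxyphenyl)-6-(methoxymethoxy)-2,3-dihydro-1-benzofuran-4-ol
Conditions: preparative SFC, amylose tris(3,5-dimethylphenylcarbamate) column, CO2–MeOH
Reagents that add atoms: none
Why: Resolution on a chiral stationary phase fixes the absolute configuration of C2 and C3 for the rest of the route, and the bromine atom allows the (2S,3R) assignment to be secured by anomalous-dispersion crystallography.

Step 8
Reactants: 15 4-methoxyacetophenone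
Product: 16 N'-[1-(4-methoxyphenyl)ethylidene]-2,4,6-tri(propan-2-yl)benzenesulfonohydrazide
Conditions: TrisNHNH2, cat. HCl, MeOH, rt
Reagents that add atoms: 2,4,6-triisopropylbenzenesulfonyl hydrazide, CC(C)c1cc(C(C)C)c(S(=O)(=O)NN)c(C(C)C)c1
Why: Acid-catalysed condensation of the ketone with the sulfonyl hydrazide gives the hydrazone needed for the Shapiro reaction.

Step 9
Reactants: 16 trisylhydrazone
Product: 18 2-[1-(4-methoxyphenyl)ethenyl]-4,4,5,5-tetramethyl-1,3,2-dioxaborolane, via vinyllithium 17 (not isolated)
Conditions: n-BuLi (2.2 equiv), TMEDA–THF, −78 to 0 °C; then iPrOBpin, −78 °C to rt; H2O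
Reagents that add atoms: 2-isopropoxy-4,4,5,5-tetramethyl-1,3,2-dioxaborolane, CC(C)OB1OC(C)(C)C(C)(C)O1
Why: The Shapiro reaction turns the hydrazone dianion into the 1-arylvinyllithium with loss of sulfinate and nitrogen, and borylation of that organolithium fixes boron on the internal vinyl carbon without regiochemical ambiguity.

Step 10
Reactants: 14 (2S,3R)-bromo phenol; 18 vinyl boronate
Product: 19 (2S,3S)-3-{3,5-dimethoxy-2-[1-(4-methoxyphenyl)ethenyl]phenyl}-2-(4-methoxyphenyl)-6-(methoxymethoxy)-2,3-dihydro-1-benzofuran-4-ol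
Conditions: Pd(OAc)2, SPhos, K3PO4, toluene–H2O, 80 °C
Reagents that add atoms: none
Why: Suzuki–Miyaura coupling with a bulky dialkylbiarylphosphine tolerates the doubly ortho-substituted bromide and the free phenol, the bromide is the only electrophilic site because C9 does not yet carry a triflate, and the C3 descriptor changes from R to S only through the change in substituent priority.

Step 11
Reactants: 19 vinyl phenol
Product: 20 (2S,3S)-3-{3,5-dimethoxy-2-[1-(4-methoxyphenyl)ethenyl]phenyl}-2-(4-methoxyphenyl)-6-(methoxymethoxy)-2,3-dihydro-1-benzofuran-4-yl trifluoromethanesulfonate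
Conditions: PhNTf2, Cs2CO3, DMF, rt
Reagents that add atoms: N-phenylbis(trifluoromethanesulfonimide), O=S(=O)(N(c1ccccc1)S(=O)(=O)C(F)(F)F)C(F)(F)F
Why: O-sulfonylation of the phenoxide with the mild triflimide reagent turns the hydroxyl on C9 into the coupling leaving group without exposing the acid-sensitive 1,1-diarylethene to triflic anhydride.

Step 12
Reactants: 20 triflate with ring B 1-arylvinyl group
Product: 22 (2S,3S,8S) MOM-protected seven-ring core, via alkylboronate 21 (not isolated)
Conditions: CuCl (cat.), (R)-DTBM-SEGPHOS, NaOtBu (cat.), HBpin, toluene, rt; then H2O, Pd(OAc)2, RuPhos, K3PO4, 80 °C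
Reagents that add atoms: none
Why: A phosphine-ligated copper hydride adds across the 1,1-diarylethene with copper on the unhindered terminal carbon and hydride on the diaryl carbon, σ-bond metathesis with pinacolborane releases the primary alkylboronate 21, and after the water quench zerovalent palladium inserts into the C9 triflate, the phosphate-activated boronate transmetalates and reductive elimination forges C7–C9. The closest known reaction types are the copper-catalysed enantioselective hydroboration of 1,1-disubstituted aryl alkenes and the intramolecular B-alkyl Suzuki–Miyaura coupling, run here in sequence in one flask. The seven-membered ring closes by reductive elimination from an eight-membered palladacycle, and because boron already sits on the terminal carbon the ring size is fixed by the hydroboration regiochemistry and the 6-exo mode open to a Heck reaction of the same substrate is excluded. The C8 centre (S) is set by catalyst-controlled facial delivery of hydride, the bisphosphine distinguishing the twisted, doubly ortho-substituted ring B from the coplanar 4-methoxyphenyl group, with the resolved C3 centre beside ring B as a secondary bias, and C8 cannot epimerise under the coupling conditions. The step needs anti-Markovnikov boron placement, which the steric cost of a tertiary diarylmethyl copper secures, and chemoselective oxidative addition, which is secured because the triflate is the only carbon–heteroatom electrophile left; phosphate is chosen over hydroxide to spare the triflate from hydrolysis.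

Step 13
Reactants: 22 MOM-protected seven-ring core
Product: 23 (2S,3S,8S) seven-ring core with free phenol on C13
Conditions: ZnBr2, n-PrSH, CH2Cl2, 0 °C
Reagents that add atoms: none
Why: Lewis-acid-assisted acetal cleavage removes the MOM group quickly while the thiol captures the methoxymethyl cation, so neither the dihydrofuran nor the freed, highly nucleophilic ring A meets strong protic acid or free formaldehyde.

Step 14
Reactants: 23 phenol; 24 3,5-dimethoxybenzaldehyde
Product: 26 C14 sulfone (23 carrying a (3,5-dimethoxyphenyl)(4-methylbenzenesulfonyl)methyl group on C14; epimers at the sulfone carbon), via benzhydrol 25 (not isolated)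
Conditions: TolSO2Na, HCO2H–H2O, THF, rt
Reagents that add atoms: sodium p-toluenesulfinate, Cc1ccc(cc1)S(=O)[O-].[Na+]
Why: Acid-mediated ortho-hydroxyalkylation of the phenol (a Friedel–Crafts-type three-component condensation) is expected at C14, the free carbon ortho to the hydroxyl and para to the dihydrofuran oxygen as in orcinol-type rings, and not at C12 between the two oxygens, and sulfinate capture of the benzhydrol gives the quinone methide precursor, whose new centre is erased in step 16.

Step 15
Reactants: 9 4-methoxybenzyl alcohol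
Product: 27 (2R,5R)-1-(4-methoxybenzyl)-2,5-dimethylthiolan-1-ium tetrafluoroborate
Conditions: (2R,5R)-2,5-dimethylthiolane, HBF4·OEt2, CH2Cl2, 0 °C to rt
Reagents that add atoms: (2R,5R)-2,5-dimethylthiolane, C[C@@H]1CC[C@@H](C)S1; tetrafluoroboric acid (diethyl ether complex), [H+].F[B-](F)(F)F
Why: The same acid-promoted SN1 S-alkylation as in step 5 applies, and because the sulfide is twofold-symmetric its two lone pairs are equivalent and a single sulfonium salt results.

Step 16
Reactants: 26 C14 sulfone; 27 chiral sulfonium salt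
Product: 30 hepta-O-methyl ether of the target (2S,3S,8S,2'R,3'R), via quinone methide 28 (not isolated), via sulfonium ylide 29 (not isolated)
Conditions: Cs2CO3, MeCN, 0 °C to rt
Reagents that add atoms: none
Why: The formal [4+1] annulation of an ortho-quinone methide with a benzylic sulfur ylide should build the second dihydrofuran trans under reagent control, since the twofold-symmetric (2R,5R)-thiolanium group shields one face of the ylide carbon, so that this carbon becomes C2' (R) after the invertive 5-exo-tet closure and the anti addition relays its configuration to C3' (R).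

Step 17
Reactants: 30 hepta-O-methyl ether
Product: 31 CNP0136963.1
Conditions: BBr3, CH2Cl2, −78 °C to rt; then H2O
Reagents that add atoms: none
Why: Lewis-acid-mediated cleavage of all seven aryl methyl ethers should give the heptaphenol, since C3, C3' and C8 carry no leaving group and cannot epimerise, and any reversible opening of the benzylic C2–O or C2'–O bonds recloses to the thermodynamically preferred trans dihydrofurans.

**Compound list**

1 | 3,5-dimethoxybenzoic acid | COc1cc(C(=O)O)cc(OC)c1 | starting material
2 | 2-bromo-3,5-dimethoxybenzoic acid | O=C(O)c1cc(OC)cc(OC)c1Br | intermediate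
3 | phloroglucinol | Oc1cc(O)cc(O)c1 | starting material
4 | 2-bromo-3,5-dimethoxybenzoyl chloride (not isolated) | O=C(Cl)c1cc(OC)cc(OC)c1Br | intermediate
5 | (2-bromo-3,5-dimethoxyphenyl)(2,4,6-trihydroxyphenyl)methanone | O=C(c1c(O)cc(O)cc1O)c1cc(OC)cc(OC)c1Br | intermediate
6 | (2-bromo-3,5-dimethoxyphenyl)[2,6-dihydroxy-4-(methoxymethoxy)phenyl]methanone | O=C(c1c(O)cc(OCOC)cc1O)c1cc(OC)cc(OC)c1Br | intermediate
7 | racemic 2-[(2-bromo-3,5-dimethoxyphenyl)(hydroxy)methyl]-5-(methoxymethoxy)benzene-1,3-diol (not isolated) | OC(c1c(O)cc(OCOC)cc1O)c1cc(OC)cc(OC)c1Br | intermediate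
8 | racemic 2-[(2-bromo-3,5-dimethoxyphenyl)(4-methylbenzenesulfonyl)methyl]-5-(methoxymethoxy)benzene-1,3-diol | Cc1ccc(cc1)S(=O)(=O)C(c1c(O)cc(OCOC)cc1O)c1cc(OC)cc(OC)c1Br | intermediate
9 | 4-methoxybenzyl alcohol | COc1ccc(CO)cc1 | starting material
10 | 1-(4-methoxybenzyl)tetrahydrothiophen-1-ium tetrafluoroborate | COc1ccc(C[S+]2CCCC2)cc1.F[B-](F)(F)F | intermediate
11 | 6-[(2-bromo-3,5-dimethoxyphenyl)methylidene]-5-hydroxy-3-(methoxymethoxy)cyclohexa-2,4-dien-1-one (ortho-quinone methide; not isolated) | O=C1C=C(OCOC)C=C(O)C1=Cc1cc(OC)cc(OC)c1Br | intermediate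
12 | (4-methoxyphenyl)(tetrahydrothiophen-1-ium-1-yl)methanide (sulfonium ylide; not isolated) | COc1ccc([CH-][S+]2CCCC2)cc1 | intermediate
13 | racemic trans-3-(2-bromo-3,5-dimethoxyphenyl)-2-(4-methoxyphenyl)-6-(methoxymethoxy)-2,3-dihydro-1-benzofuran-4-ol (1:1 mixture of the (2S,3R) and (2R,3S) enantiomers) | Brc1c(OC)cc(OC)cc1[C@H]1c2c(O)cc(OCOC)cc2O[C@@H]1c1ccc(OC)cc1.Brc1c(OC)cc(OC)cc1[C@@H]1c2c(O)cc(OCOC)cc2O[C@H]1c1ccc(OC)cc1 | intermediate
14 | (2S,3R)-3-(2-bromo-3,5-dimethoxyphenyl)-2-(4-methoxyphenyl)-6-(methoxymethoxy)-2,3-dihydro-1-benzofuran-4-ol | Brc1c(OC)cc(OC)cc1[C@H]1c2c(O)cc(OCOC)cc2O[C@@H]1c1ccc(OC)cc1 | intermediate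
15 | 4-methoxyacetophenone | CC(=O)c1ccc(OC)cc1 | starting material
16 | N'-[1-(4-methoxyphenyl)ethylidene]-2,4,6-tri(propan-2-yl)benzenesulfonohydrazide | COc1ccc(cc1)C(C)=NNS(=O)(=O)c1c(C(C)C)cc(C(C)C)cc1C(C)C | intermediate
17 | [1-(4-methoxyphenyl)ethenyl]lithium (not isolated) | [Li]C(=C)c1ccc(OC)cc1 | intermediate
18 | 2-[1-(4-methoxyphenyl)ethenyl]-4,4,5,5-tetramethyl-1,3,2-dioxaborolane | C=C(B1OC(C)(C)C(C)(C)O1)c1ccc(OC)cc1 | intermediate
19 | (2S,3S)-3-{3,5-dimethoxy-2-[1-(4-methoxyphenyl)ethenyl]phenyl}-2-(4-methoxyphenyl)-6-(methoxymethoxy)-2,3-dihydro-1-benzofuran-4-ol | C=C(c1ccc(OC)cc1)c1c(OC)cc(OC)cc1[C@H]1c2c(O)cc(OCOC)cc2O[C@@H]1c1ccc(OC)cc1 | intermediate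
20 | (2S,3S)-3-{3,5-dimethoxy-2-[1-(4-methoxyphenyl)ethenyl]phenyl}-2-(4-methoxyphenyl)-6-(methoxymethoxy)-2,3-dihydro-1-benzofuran-4-yl trifluoromethanesulfonate (key-step precursor) | C=C(c1ccc(OC)cc1)c1c(OC)cc(OC)cc1[C@H]1c2c(OS(=O)(=O)C(F)(F)F)cc(OCOC)cc2O[C@@H]1c1ccc(OC)cc1 | intermediate
21 | (2S,3S)-3-{3,5-dimethoxy-2-[(1S)-1-(4-methoxyphenyl)-2-(4,4,5,5-tetramethyl-1,3,2-dioxaborolan-2-yl)ethyl]phenyl}-2-(4-methoxyphenyl)-6-(methoxymethoxy)-2,3-dihydro-1-benzofuran-4-yl trifluoromethanesulfonate (not isolated) | COc1ccc([C@H](CB2OC(C)(C)C(C)(C)O2)c2c(OC)cc(OC)cc2[C@H]2c3c(OS(=O)(=O)C(F)(F)F)cc(OCOC)cc3O[C@@H]2c2ccc(OC)cc2)cc1 | intermediate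
22 | (2S,3S,8S) MOM-protected seven-ring core (key-step product): trans dihydrofuran on C10/C11 with 4-methoxyphenyl on C2; dimethoxy ring B joining C3 and C8; C7H2 on C9; 4-methoxyphenyl on C8; OMOM on C13 | COc1ccc([C@@H]2Cc3c4c(cc(OCOC)c3)O[C@H](c3ccc(OC)cc3)[C@H]4c3cc(OC)cc(OC)c32)cc1 | intermediate
23 | (2S,3S,8S) seven-ring core with free phenol on C13 | COc1ccc([C@@H]2Cc3c4c(cc(O)c3)O[C@H](c3ccc(OC)cc3)[C@H]4c3cc(OC)cc(OC)c32)cc1 | intermediate
24 | 3,5-dimethoxybenzaldehyde | COc1cc(C=O)cc(OC)c1 | starting material
25 | C14 benzhydrol: 23 carrying a (3,5-dimethoxyphenyl)(hydroxy)methyl group on C14 (epimers at the carbinol carbon; not isolated) | COc1ccc([C@@H]2Cc3c4c(cc(O)c3C(O)c3cc(OC)cc(OC)c3)O[C@H](c3ccc(OC)cc3)[C@H]4c3cc(OC)cc(OC)c32)cc1 | intermediate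
26 | C14 sulfone: 23 carrying a (3,5-dimethoxyphenyl)(4-methylbenzenesulfonyl)methyl group on C14 (epimers at the sulfone carbon) | COc1ccc([C@@H]2Cc3c4c(cc(O)c3C(c3cc(OC)cc(OC)c3)S(=O)(=O)c3ccc(C)cc3)O[C@H](c3ccc(OC)cc3)[C@H]4c3cc(OC)cc(OC)c32)cc1 | intermediate
27 | (2R,5R)-1-(4-methoxybenzyl)-2,5-dimethylthiolan-1-ium tetrafluoroborate | C[C@@H]1CC[C@@H](C)[S+]1Cc1ccc(OC)cc1.F[B-](F)(F)F | intermediate
28 | ring A ortho-quinone methide: carbonyl at C13 and exocyclic C14=CH(3,5-dimethoxyphenyl) on the seven-ring core (not isolated) | COc1ccc([C@@H]2CC3=C4C(=CC(=O)C3=Cc3cc(OC)cc(OC)c3)O[C@H](c3ccc(OC)cc3)[C@H]4c3cc(OC)cc(OC)c32)cc1 | intermediate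
29 | [(2R,5R)-2,5-dimethylthiolan-1-ium-1-yl](4-methoxyphenyl)methanide (chiral sulfonium ylide; not isolated) | C[C@@H]1CC[C@@H](C)[S+]1[CH-]c1ccc(OC)cc1 | intermediate
30 | hepta-O-methyl ether of the target (2S,3S,8S,2'R,3'R) | COc1ccc([C@@H]2Cc3c4c(cc5c3[C@@H](c3cc(OC)cc(OC)c3)[C@H](c3ccc(OC)cc3)O5)O[C@H](c3ccc(OC)cc3)[C@H]4c3cc(OC)cc(OC)c32)cc1 | intermediate
31 | CNP0136963.1 (2S,3S,8S,2'R,3'R) | Oc1ccc([C@@H]2Cc3c4c(cc5c3[C@@H](c3cc(O)cc(O)c3)[C@H](c3ccc(O)cc3)O5)O[C@H](c3ccc(O)cc3)[C@H]4c3cc(O)cc(O)c32)cc1 | target

**Step count and risks**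

Total step count: 17. Longest linear sequence: 13 steps (1 to 31 through steps 1–4, 6, 7, 10–14, 16 and 17); steps 5, 8, 9 and 15 prepare the side reagents.

Steps most likely to fail:

1. Step 12. Transmetalation of the hindered primary pinacol boronate into an eight-membered palladacycle may be slower than hydrolysis of the triflate or protodeboronation, and hydride delivery to the congested alkene may be incompletely face-selective. Fallback: setting out from 20, the hydroboration is run alone and boronate 21 is oxidised (NaBO3, THF–H2O) to the (S)-primary alcohol F1. Iodination (iodine, PPh3, imidazole) gives the iodide F2, zinc insertion (Zn, LiCl, THF) gives the alkylzinc iodide F3, and an intramolecular Negishi coupling with the C9 triflate (Pd(OAc)2, SPhos, THF, 60 °C) forms the same C7–C9 bond and comes back to the route at 22. C8, already set by the copper catalyst, is not touched.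

2. Step 14. The three-component condensation may stall at the crowded C14 position, drift toward C12 under reversible acid conditions, or lose the quinone methide to capture by a second phenol molecule. Fallback: the aryl group is brought in as a nucleophile instead. Setting out from 23, Vilsmeier–Haack formylation (POCl3, DMF, 0 °C to rt; aqueous NaOAc), an irreversible substitution expected para to the dihydrofuran oxygen, gives the C14 aldehyde F4. Grignard addition of 3,5-dimethoxyphenylmagnesium bromide (excess, THF, 0 °C) then gives benzhydrol 25, where the route is rejoined, and sulfinate capture as in step 14 leads to 26.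

3. Step 6. The second ortho hydroxyl may ionise under the basic conditions, which would lower the electrophilicity of the quinone methide and divert the ylide or the sulfonium salt into proton transfer and O-benzylation. Fallback: that oxygen is masked for the annulation. Setting out from 6, allylation of one of the two equivalent ortho hydroxyls (allyl bromide, K2CO3, acetone, rt; the second stays hydrogen-bonded to the carbonyl) gives the allyl ether ketone F5. Reduction as in step 4 gives the benzhydrol F6 and sulfinate capture gives the sulfone F7. With Cs2CO3 and 10 in MeCN, F7 should give the neutral quinone methide F8, which takes up ylide 12 to give the racemic trans allyl ether F9. Deallylation (Pd(PPh3)4, morpholine, THF, rt), which leaves the hindered aryl bromide untouched, comes back to the route at 13.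

Further compounds
F1 | step 12 | (2S,3S)-3-{2-[(1S)-2-hydroxy-1-(4-methoxyphenyl)ethyl]-3,5-dimethoxyphenyl}-2-(4-methoxyphenyl)-6-(methoxymethoxy)-2,3-dihydro-1-benzofuran-4-yl trifluoromethanesulfonate | COc1ccc([C@H](CO)c2c(OC)cc(OC)cc2[C@H]2c3c(OS(=O)(=O)C(F)(F)F)cc(OCOC)cc3O[C@@H]2c2ccc(OC)cc2)cc1
F2 | step 12 | (2S,3S)-3-{2-[(1S)-2-iodo-1-(4-methoxyphenyl)ethyl]-3,5-dimethoxyphenyl}-2-(4-methoxyphenyl)-6-(methoxymethoxy)-2,3-dihydro-1-benzofuran-4-yl trifluoromethanesulfonate | COc1ccc([C@H](CI)c2c(OC)cc(OC)cc2[C@H]2c3c(OS(=O)(=O)C(F)(F)F)cc(OCOC)cc3O[C@@H]2c2ccc(OC)cc2)cc1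
F3 | step 12 | alkylzinc iodide derived from F2 (C–ZnI in place of C–I; not isolated) | COc1ccc([C@H](C[Zn]I)c2c(OC)cc(OC)cc2[C@H]2c3c(OS(=O)(=O)C(F)(F)F)cc(OCOC)cc3O[C@@H]2c2ccc(OC)cc2)cc1
F4 | step 14 | C14 aldehyde: 23 carrying a formyl group on C14 | COc1ccc([C@@H]2Cc3c4c(cc(O)c3C=O)O[C@H](c3ccc(OC)cc3)[C@H]4c3cc(OC)cc(OC)c32)cc1
F5 | step 6 | (2-bromo-3,5-dimethoxyphenyl)[2-hydroxy-4-(methoxymethoxy)-6-(prop-2-en-1-yloxy)phenyl]methanone | O=C(c1c(O)cc(OCOC)cc1OCC=C)c1cc(OC)cc(OC)c1Br
F6 | step 6 | racemic 2-[(2-bromo-3,5-dimethoxyphenyl)(hydroxy)methyl]-5-(methoxymethoxy)-3-(prop-2-en-1-yloxy)phenol (not isolated) | OC(c1c(O)cc(OCOC)cc1OCC=C)c1cc(OC)cc(OC)c1Br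
F7 | step 6 | racemic 2-[(2-bromo-3,5-dimethoxyphenyl)(4-methylbenzenesulfonyl)methyl]-5-(methoxymethoxy)-3-(prop-2-en-1-yloxy)phenol | Cc1ccc(cc1)S(=O)(=O)C(c1c(O)cc(OCOC)cc1OCC=C)c1cc(OC)cc(OC)c1Br
F8 | step 6 | 6-[(2-bromo-3,5-dimethoxyphenyl)methylidene]-3-(methoxymethoxy)-5-(prop-2-en-1-yloxy)cyclohexa-2,4-dien-1-one (not isolated) | O=C1C=C(OCOC)C=C(OCC=C)C1=Cc1cc(OC)cc(OC)c1Br
F9 | step 6 | racemic trans-3-(2-bromo-3,5-dimethoxyphenyl)-2-(4-methoxyphenyl)-6-(methoxymethoxy)-4-(prop-2-en-1-yloxy)-2,3-dihydro-1-benzofuran (1:1 mixture of the (2S,3R) and (2R,3S) enantiomers) | Brc1c(OC)cc(OC)cc1[C@H]1c2c(OCC=C)cc(OCOC)cc2O[C@@H]1c1ccc(OC)cc1.Brc1c(OC)cc(OC)cc1[C@@H]1c2c(OCC=C)cc(OCOC)cc2O[C@H]1c1ccc(OC)cc1
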